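Readings and results come from a simulation with made-up constants; noise was put on by code.

Read each run as a straight line with a fast excess laid on top of it, and ask what that excess does to a rate taken at a fixed conversion.

| setting | beta | eta | alpha | flask |
|---|---|---|---|---|
| substrate | 0.013 M | 0.030 M | 0.020 M | 0.020 M |
| coupling partner | 1.2 equiv | 1.2 equiv | 0.60 equiv | 1.20 equiv |
| free catalyst | 0.2 mol% | 0.2 mol% | 0.2 mol% | 0.2 mol% |
| remark | run made earlier | run made earlier | run made earlier |  |

- beta (time / d: product / %): 0.250: 5.4; 0.417: 8.8; 0.625: 10.3; 0.833: 11.8; 1.25: 14.4; 2.00: 17.7; 3.00: 22.9
- eta (time / d: product / %): 0.500: 27.8; 0.833: 34.4; 1.25: 40.3; 1.67: 44.5; 2.50: 52.5; 3.00: 57.0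
- alpha (time / d: product / %): 0.250: 6.3; 0.500: 9.2; 0.833: 11.4; 1.67: 15.9; 3.00: 21.6

(readings scatter by 0.3 percentage points)

* factor on the rate of making product when 20 % of the substrate are converted if free catalyst is charged twice over
* factor on the rate when 20 % of the substrate are converted if free catalyst is charged at 1 mol% instead



Two chemists differ over the flask. The first says that a rate follows its catalyst, so a double charge gives twice the rate and 1 mol% gives 5.00 times the rate.

The second, whose reckoning I follow, answers that the mark is a conversion and not a time. More catalyst reaches it earlier, on a steeper part of the curve. Her argument starts from the late slopes, which are 6.31 × 10⁻⁴ M/d in the beta run and 0.00286 M/d in the eta run. The flask has their equivalents and loading, with a concentration between theirs, so interpolating on logarithms gives it a line of 0.00138 M/d.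

Each line, run back to zero time, leaves an intercept: 0.00108 M for beta and 0.00851 M for eta. Interpolated the same way, this gives 0.00313 M for the flask. Call this the burst capacity, the product a flask makes above its line, which grows in proportion to the catalyst if the curve does. The first eta reading gives a burst lifetime of 0.299 d, and the excess rate is the capacity still unused divided by that lifetime.

The mark is 0.00400 M, larger than the capacity, so in the flask the line must supply the difference, which takes about 0.631 d. The rate there is about 0.00265 M/d. With a double charge the capacity exceeds the mark. Counting the whole mark against it leaves 0.0103 M/d, a factor of 3.90.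

The first chemist keeps one region within this reckoning. Compared at one fixed time and not at a mark, a curve that grows in proportion to the catalyst has twice the rate, as he says.

The forecast takes the second side, reading “a fast burst that dies with a lifetime of about 0.3 d”, and gives 4.7 and 17.5, higher on the double charge than my reckoning.

    coupling partner + free catalyst ⇌ catalyst intermediate A (K = 7.70 /M, k = 2500 /M/h)
    substrate + catalyst intermediate A → catalyst intermediate B (k = 6000 /M/h)
    catalyst intermediate B ⇌ catalyst intermediate C (K = 0.770, k = 230 /h)
    catalyst intermediate C → by-product + catalyst intermediate D (k = 1000 /h)
    catalyst intermediate D → free catalyst + product (k = 5600 /h)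
    coupling partner ⇌ dormant form (K = 3.90, k = 0.110 /h)

The flask gives 3.99 for the double charge, reaching the mark at 0.700 d with a rate of 0.00263 M/d. At 0.400 d in the flask, free catalyst, the resting state, stands at 92.5 % of its charge, while coupling partner is down to 34.1 % of its own and dormant form holds 0.0128 M. At 1 mol% the capacity becomes 0.0157 M, which is 3.92 times the mark, and the rate reckoned from what remains is 17.3 times that of the flask, where the simulated factor is 14.3.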